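If the rate at a fixed catalyst charge goes as the starting material S to a power n, the apparent order, then the east run can be carried over to the north run, since both hold 0.0300 M of catalyst.

| flask | starting material | catalyst | time |
|---|---|---|---|
| south | 0.600 M | 0.0600 M |  |
| east | 0.600 M | 0.0300 M |  |
| south-west | 0.300 M | 0.0600 M |  |
| north | 1.80 M | 0.0300 M | 79 min |

| run | time / min | [product] / M |
|---|---|---|
| south run | 4.5 | 0.040 |
| south run | 14 | 0.119 |
| south run | 26 | 0.208 |
| south run | 41 | 0.315 |
| south run | 59 | 0.405 |
| south run | 79 | 0.474 |
| east run | 4.5 | 0.018 |
| east run | 14 | 0.074 |
| east run | 26 | 0.128 |
| east run | 41 | 0.197 |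
| east run | 59 | 0.264 |
| east run | 79 | 0.332 |
| south-west run | 4.5 | 0.025 |
| south-west run | 14 | 0.075 |
| south-west run | 26 | 0.128 |
| south-west run | 41 | 0.170 |
| south-west run | 59 | 0.214 |
| south-west run | 79 | 0.243 |

(standard deviation of a reading: 0.006 M)

- Overall: starting material -> product, with catalyst as catalyst.
- Constant volume, constant temperature.
- The analysis sees a species whether free or bound.
- An order is taken over about fifteen percent of the charge, up and down.

1. how the opening rate goes with [catalyst] round the charge of the south run: the exponent of the rate at two percent of starting material gone to product
2. how the opening rate goes with [starting material] round the charge of the south run: the exponent of the rate at two percent of starting material gone to product (one fixed amount of product, the same in the runs compared)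
3. product in the north run at 79 min, as a share of the starting material charged

Take S_c as the charge and m = 1 − n. Integrating this rate law (the integrated rate law, which we call the substrate clock), we find that S^m falls by equal amounts in equal times at one catalyst charge, whatever S_c is. For n between 0 and 1 this gives us two bounds for the north run. At n = 1 it converts the same share as the east run, 55.3%, our upper bound. At n = 0 it makes the same molarity, a share of 18.4%, our lower bound.

We tighten the bracket with a reading of n. At 14 min, the south run, at twice the charge of the south-west run and the same catalyst, is held against the south-west run:

n = ln(0.119 M / 0.075 M) / ln(2) = 0.666 ± 0.136, so m = 0.334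

The clock θ is the fall of (S/S_c)^m over 79 min at this catalyst charge, counted on the east charge:

θ = 1 − (1 − 0.332 M / 0.600 M)^m = 0.236

For the north run, the share f converted is then:

f = 1 − (1 − θ(0.600 M / 1.80 M)^m)^(1/m) = 41.4%

Moving n by its scatter gives a bracket from 35.8% to 47.2%.

The forecast gives 0.75 in catalyst, 0.6 in starting material and 34% for the north run. Its ground, in its own words: “A saturation fit gives K about 0.8 M”. Its share stands below our bracket, and we commit to 41.4%.

The north run gives 40.9%, inside our bracket. Round the charge of the south run, the opening rate has orders of 0.78 in catalyst and 0.70 in starting material.

catalyst + starting material ⇌ catalyst-substrate complex (1.338 L mol⁻¹ min⁻¹, 4.380 min⁻¹); catalyst-substrate complex → product + catalyst (4.494 min⁻¹); 2 catalyst ⇌ resting dimer, settled at all times (4.910 L mol⁻¹); 2 starting material ⇌ idle substrate dimer, settled at all times (1.100 L mol⁻¹) At one fixed amount of product, the south-west run went at 0.60 of the rate of the south run. Read back from its result, the north run ran a clock of 0.232 on the east charge. At that pace a quarter of the charge of the east run has turned at 31.2 min, and in the east run itself the product comes to a quarter of the charge at 30.5 min.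

The runs come from a simulation on assumed constants, and the scatter is random.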